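The earlier runs and the new flask were computed with constants of no real substance.

I counted the Z first. The flasks below differ in how things go in, and the question is which ends with the most Q.

| flask | Z | D | X | remark | time |
|---|---|---|---|---|---|
| theta | 33 mM | 23.1 mM | 132 mM | run made earlier |  |
| delta | 33 mM | 12 mM | 132 mM | run made earlier |  |
| beta | 33 mM | 46 mM | 132 mM | run made earlier |  |
| larch | 33 mM (in portions, 5, over 25 h) | 23.1 mM | 132 mM | first portion at the start, last at 25 h | 40 h |
| alder | 33 mM | 23.1 mM | 132 mM | everything together at the start | 40 h |
| oak | 33 mM | 23.1 mM | 132 mM (fed, over 25 h) | all else is in the flask from the start; the feed brings no volume worth counting | 40 h |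
| elm | 33 mM (fed, over 25 h) | 23.1 mM | 132 mM | all else is in the flask from the start; the feed brings no volume worth counting | 40 h |

- the flask with the highest amount of Q, in percent of the Z charged ("all alike" if they lie within 1.5 percentage points) (larch / alder / oak / elm / all alike)
- final Q, as a percentage of the Z charged, in larch
- final Q, as a percentage of the Z charged, in alder
- final Q, as a percentage of the Z charged, in oak
- final Q, as a percentage of the Z charged, in elm

- theta (time / h: Q / %, E / %): 5.00: 21.1, 4.8; 10.0: 26.4, 4.9; 15.0: 27.9, 9.3; 20.0: 28.3, 9.9; 25.0: 29.5, 9.1
- delta (time / h: Q / %, E / %): 3.00: 23.6, 0; 8.00: 37.9, 2.9; 15.0: 47.7, 4.9; 25.0: 53.9, 5.0; 30.0: 56.1, 4.3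
- beta (time / h: Q / %, E / %): 3.00: 10.3, 3.9; 8.00: 9.9, 8.3; 15.0: 11.2, 9.8; 25.0: 10.2, 13.6; 30.0: 10.4, 12.6

(each reading ± 1 percentage point)

In beta, with D above Z, Q still held near 10.4%, so I took it that X competes with D for Z from the start, and that Z beyond the D charge is open to X as well. I named the excess of Z over D, as a fraction of the Z charge, the uncovered share, which here is 30.0%. Theta's last Q of 29.5% stood beside it, so my first answer was that number for larch, alder, oak and elm alike.

The objection came from delta, whose uncovered share is 63.6% but whose Q had reached 56.1% at 30.0 h, so uncovered Z needs X and time. I went round again, taking Q as the uncovered share minus the Z still standing, and read a pseudo-first-order constant from delta's shrinking gap: 0.0884 h⁻¹ early but 0.0499 h⁻¹ late, which I read as X fading.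

That matters for elm, where the feed passes the D charge at 17.5 h and ends at 25 h. I placed the arrival of its uncovered Z around 21.2 h, and at the late constant I reckoned that 39.2% of it stayed unconverted at 40 h, which gave me a Q of 18.2%. Alder, with its Z present from the start, I kept near the uncovered share.

The forecast named alder, with 20.5% for larch, 31% for alder, 27.5% for oak and 21% for elm, on the ground that “late Z meets depleted X”. For elm it stood above my figure.

The flasks gave 21.2% in larch, 30.6% in alder, 27.0% in oak and 21.9% in elm, so alder led.

    Z + D → L (k = 0.620 L mol⁻¹ min⁻¹)
    X + L → E (k = 0.00380 L mol⁻¹ min⁻¹)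
    Z + X → Q (k = 0.0170 L mol⁻¹ min⁻¹)
    2 X → G (k = 0.00420 L mol⁻¹ min⁻¹)
    L → J (k = 0.00200 min⁻¹)

In elm at 40.0 h, Q 21.9% and Z 8.55% together made 30.4%, close to the uncovered share of 30.0%, so the missing Q was Z still waiting. The conversion of 2 X into G is the largest single effect on the Q gap between alder and larch: 9.3 percentage points with that step, 1.1 points without it. A neighbouring flask, the same as alder but with 130 mM of Z, has an uncovered share of 82.2%, and there Q 62.1% and Z 20.2% together made 82.3%.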